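In percent of the first end groups charged, the links of the grey run stood at 14.5% and 14.1% in its earlier two readings and at 16.9% and 19.1% in its later two. Tuesday's flask has the grey charge and is read at 40 h, so I turned the question round and asked what the readings would have to show for links to be rising steadily towards the end.

| flask | first end groups | second end groups | remark | time |
|---|---|---|---|---|
| grey | 0.032 M | 0.0314 M | run made earlier |  |
| teal | 0.045 M | 0.0314 M | run made earlier |  |
| violet | 0.070 M | 0.0314 M | run made earlier |  |
| Monday's | 0.032 M | 0.0314 M (fed, over 25 h) | all else is in the flask from the start; the feed brings no volume worth counting | 40 h |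
| Tuesday's | 0.032 M | 0.0314 M | everything together at the start | 40 h |
| Saturday's | 0.032 M | 0.0314 M (in portions, 3, over 25 h) | first portion at the start, last at 25 h | 40 h |
| Wednesday's | 0.032 M (fed, over 25 h) | 0.0314 M | all else is in the flask from the start; the feed brings no volume worth counting | 40 h |

| run | time / h | links / % | first end groups / % |
|---|---|---|---|
| grey | 6.00 | 14.5 | 60.6 |
| grey | 12.0 | 14.1 | 40.5 |
| grey | 20.0 | 16.9 | 29.2 |
| grey | 25.0 | 19.1 | 25.3 |
| teal | 8.00 | 15.2 | 53.6 |
| teal | 15.0 | 16.7 | 40.6 |
| teal | 25.0 | 14.6 | 32.1 |
| teal | 30.0 | 14.8 | 28.4 |
| violet | 2.50 | 9.5 | 79.5 |
| violet | 6.00 | 10.6 | 62.8 |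
| violet | 15.0 | 12.5 | 46.4 |
| violet | 30.0 | 13.1 | 33.1 |

(scatter of a reading: 1 percentage point)



* the flask that comes out highest in amount of links, in percent of the first end groups charged, or "all alike" when all lie within 1.5 percentage points (Monday's / Tuesday's / Saturday's / Wednesday's / all alike)
* links at the end, in percent of the first end groups charged, Monday's
* links at the end, in percent of the first end groups charged, Tuesday's
* links at the end, in percent of the first end groups charged, Saturday's
* links at the end, in percent of the first end groups charged, Wednesday's

I took the hold ratio, the sum of the later two links readings over the sum of the earlier two, pooled over the grey, teal and violet runs, which came to 1.13. Links growing in step with time would have given the ratio of the time sums, 2.50 on the grey times, and the readings stand well below that. So I read links as nearly level and put Tuesday's between the grey mean of 16.1% and the mean of its later two readings, 18.0%. The earlier runs show no feed, but I expected the fed flasks to end lower.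

The forecast said “The batch flask therefore ends slightly highest”, naming Tuesday's with 30% (range 26% to 34%), and gave Monday's 27%, Saturday's 28% and Wednesday's 28.5%, so its Tuesday's figure lay above mine.

The flasks gave 11.5% for Monday's, 17.3% for Tuesday's, 13.5% for Saturday's and 5.17% for Wednesday's, so Tuesday's came highest, and the forecast for Tuesday's stood 13 percentage points too high.

    first end groups + second end groups → links (k = 6.00 × 10⁻⁴ L mol⁻¹ s⁻¹)
    first end groups + second end groups → rings, rate k2*[first end groups] as long as [second end groups] is above zero (k = 8.20 × 10⁻⁶ s⁻¹)
    first end groups ⇌ dormant form (K = 30.0, k = 7.30 × 10⁻⁶ s⁻¹)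
    2 second end groups → homo dimer (k = 0.00160 L mol⁻¹ s⁻¹)

Tuesday's links went from 17.3% at 20.0 h to 17.3% at 40.0 h, with second end groups at 0% and 0%, so the hold ratio, taken here on one value at each time and not on sums of readings, was 1.00, against the 1.13 read from the runs. The neighbour is Wednesday's flask read at 96.0 h instead of 40.0 h. Its second end groups stood at 0% at the earlier time, and its first end groups fell from 39.4% to 10.6% between the two times, while its links went from 5.17% to 5.17%, a hold ratio, again on one value at each time, of 1.00.

Readings and results stem from a simulated flask for substances that don't exist; the scatter is artificial.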